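C6–CH3 and C8–CH3 are cut back to two C–I bonds (twofold Negishi methylation), and these to C–H bonds (N-iodosuccinimide). The last operation in the forward direction is hydrogenolysis of two benzyl ethers.
The strategy rests on C6 and C8 of ring A. They are the only C–H carbons of a 5,7-dioxygenated chroman-4-one, and each lies ortho/para to the three donors O1, O5 and O7. Both are therefore iodinated without any regiochemical question, and each takes up one iodine only.
The C2 stereocentre is traced to a ligand-controlled copper hydride conjugate reduction of the achiral 2-heptadecylchromone. This is preferred to an oxa-Michael closure of the open enone, which cyclises on its own and reversibly with base.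
The chromone comes from a 1,3-diketone made from dibenzylated phloroacetophenone and octadecanoyl chloride. Ring A is bought, ring C is closed in step 3 by cyclodehydration, and no ring is formed afterwards.
Benzyl ethers are chosen because they withstand the acid used in ring closure and iodination, and they leave under neutral conditions that cannot open ring C.

Key step: step 6

Assumption: (R)-DTBM-SEGPHOS is taken to direct hydride to the C2 face that gives the S configuration, by analogy with its sense on β-substituted cyclic enones; the sense is to be confirmed on the first run, and the S ligand is used if it proves opposite.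

Step 1
Reactants: 1 2',4',6'-trihydroxyacetophenone; 2 benzyl bromide
Product: 3 2'-hydroxy-4',6'-bis(benzyloxy)acetophenone
Conditions: BnBr (2.1 equiv), K2CO3 (2.2 equiv), DMF, rt
Reagents that add atoms: benzyl bromide, BrCc1ccccc1
Why: Williamson ether synthesis in which the 4'-hydroxyl and one of the two equivalent ortho hydroxyls are alkylated, while the remaining ortho hydroxyl is held in a strong hydrogen bond to the acetyl carbonyl and stays free for the later ring closure.

Step 2
Reactants: 3 2'-hydroxy-4',6'-bis(benzyloxy)acetophenone; 4 octadecanoyl chloride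
Product: 5 1-[2,4-bis(benzyloxy)-6-hydroxyphenyl]icosane-1,3-dione
Conditions: LiN(SiMe3)2 (3.2 equiv), THF, −78 → −20 °C; 4 (1.05 equiv), −78 °C → rt; 1 M HCl quench
Reagents that add atoms: octadecanoyl chloride, CCCCCCCCCCCCCCCCCC(=O)Cl
Why: Claisen-type C-acylation of the lithium phenoxide–enolate dianion (the direct form of the Baker–Venkataraman diketone synthesis), in which any O-acylated material is carried to the same diketone by acyl migration and the third equivalent of base stores the product as its stable enolate.

Step 3
Reactants: 5 1-[2,4-bis(benzyloxy)-6-hydroxyphenyl]icosane-1,3-dione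
Product: 6 5,7-bis(benzyloxy)-2-heptadecyl-4H-chromen-4-one
Conditions: TsOH·H2O (10 mol %), toluene, 90 °C
Reagents that add atoms: none
Why: Acid-catalysed cyclodehydration of a 1-(2-hydroxyaryl)-1,3-diketone, the classical chromone synthesis, in which the free phenol adds to the aliphatic ketone and loss of water closes the pyranone ring C while the benzyl ethers tolerate the catalytic sulfonic acid.

Step 4
Reactants: 6 5,7-bis(benzyloxy)-2-heptadecyl-4H-chromen-4-one
Product: 8 (S)-5,7-bis(benzyloxy)-2-heptadecylchroman-4-one, via silyl enol ether 7 (not isolated)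
Conditions: Cu(OAc)2·H2O (5 mol %), (R)-DTBM-SEGPHOS (5.5 mol %), (EtO)2MeSiH (2 equiv), toluene, 0 °C → rt; then 1 M HCl, THF, 0 °C
Reagents that add atoms: none
Why: Asymmetric copper hydride conjugate reduction, a reaction type established for 2-alkylchromones, in which the ligated copper hydride formed from Cu(OAc)2 and the silane delivers hydride to C2 of the planar enone from the face left open by the chiral bisphosphine and so sets C2 as S, while the enolate is stored as silyl enol ether 7 until mild hydrolysis so that the C4 ketone is not reduced and ring C is not opened.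

Step 5
Reactants: 8 (S)-5,7-bis(benzyloxy)-2-heptadecylchroman-4-one; 9 N-iodosuccinimide
Product: 11 (S)-5,7-bis(benzyloxy)-2-heptadecyl-6,8-diiodochroman-4-one, via 8-iodochromanone 10 (not isolated)
Conditions: NIS (2.3 equiv), CF3CO2H (0.3 equiv), CH2Cl2/MeCN, 0 °C → rt, dark
Reagents that add atoms: N-iodosuccinimide, O=C1CCC(=O)N1I
Why: Electrophilic aromatic iodination with acid-activated NIS, expected first at the less crowded C8 and then at C6, which needs no regiocontrol because these are the only C–H carbons of ring A, stops at one iodine per carbon, is tolerated by the benzyl ethers and does not touch C2.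

Step 6
Reactants: 11 (S)-5,7-bis(benzyloxy)-2-heptadecyl-6,8-diiodochroman-4-one; 12 methylzinc chloride
Product: 14 (S)-5,7-bis(benzyloxy)-2-heptadecyl-6,8-dimethylchroman-4-one, via 6-iodo-8-methylchromanone 13 (not isolated)
Conditions: MeZnCl (2 M in THF, 5 equiv), Pd(P(t-Bu)3)2 (10 mol %), THF/NMP, rt → 50 °C, under argon; then aq NH4Cl
Reagents that add atoms: methylzinc chloride, C[Zn]Cl
Why: This is a Negishi cross-coupling run twice on one arene: the monoligated zerovalent palladium released from Pd(P(t-Bu)3)2 inserts into a C–I bond, methyl passes from zinc to palladium, and reductive elimination forms the aryl–CH3 bond, expected first at the less crowded C8 (13) and then at C6 between the two benzyloxy groups. The closest known reaction type is the methylation of di-ortho-oxygenated aryl iodides with methylzinc halides under palladium catalysis with bulky trialkylphosphines. No ring is closed and no stereocentre is formed; C2 is a spectator and keeps its S configuration because the medium holds no Brønsted base able to start a retro-oxa-Michael opening of ring C. Regioselectivity is not required, since C6 and C8 carry the only carbon–halogen bonds and both have to react. The selectivity that is required is chemoselectivity for C–I over the C4 ketone and its C3 protons, and it is secured by the low nucleophilicity and basicity of an organozinc halide and by the vinylogous-ester character and the 5-benzyloxy shielding of that carbonyl. Loss of iodine through a second transmetalation to an arylzinc species is held back by the electron-rich bulky phosphine, which speeds reductive elimination, by the lack of β-hydrogens in methyl and by the excess of 12.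

Step 7
Reactants: 14 (S)-5,7-bis(benzyloxy)-2-heptadecyl-6,8-dimethylchroman-4-one
Product: 15 (S)-2-heptadecyl-5,7-dihydroxy-6,8-dimethylchroman-4-one
Conditions: H2 (1 atm), 10 % Pd/C, EtOAc/EtOH, rt
Reagents that add atoms: none
Why: Hydrogenolysis of the two aryl benzyl ethers over palladium on carbon under neutral conditions, which leaves the electron-rich, hydrogen-bonded C4 aryl ketone and the C2 stereocentre unchanged and should give the target.

Compound list
1 | 2',4',6'-trihydroxyacetophenone | CC(=O)c1c(O)cc(O)cc1O | starting material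
2 | benzyl bromide | BrCc1ccccc1 | starting material
3 | 2'-hydroxy-4',6'-bis(benzyloxy)acetophenone | CC(=O)c1c(O)cc(OCc2ccccc2)cc1OCc1ccccc1 | intermediate
4 | octadecanoyl chloride | CCCCCCCCCCCCCCCCCC(=O)Cl | starting material
5 | 1-[2,4-bis(benzyloxy)-6-hydroxyphenyl]icosane-1,3-dione | CCCCCCCCCCCCCCCCCC(=O)CC(=O)c1c(O)cc(OCc2ccccc2)cc1OCc1ccccc1 | intermediate
6 | 5,7-bis(benzyloxy)-2-heptadecyl-4H-chromen-4-one | CCCCCCCCCCCCCCCCCC1=CC(=O)c2c(OCc3ccccc3)cc(OCc3ccccc3)cc2O1 | intermediate
7 | (S)-5,7-bis(benzyloxy)-4-{[diethoxy(methyl)silyl]oxy}-2-heptadecyl-2H-chromene | CCCCCCCCCCCCCCCCC[C@H]1C=C(O[Si](C)(OCC)OCC)c2c(OCc3ccccc3)cc(OCc3ccccc3)cc2O1 | intermediate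
8 | (S)-5,7-bis(benzyloxy)-2-heptadecylchroman-4-one | CCCCCCCCCCCCCCCCC[C@H]1CC(=O)c2c(OCc3ccccc3)cc(OCc3ccccc3)cc2O1 | intermediate
9 | N-iodosuccinimide | O=C1CCC(=O)N1I | starting material
10 | (S)-5,7-bis(benzyloxy)-2-heptadecyl-8-iodochroman-4-one | CCCCCCCCCCCCCCCCC[C@H]1CC(=O)c2c(OCc3ccccc3)cc(OCc3ccccc3)c(I)c2O1 | intermediate
11 | (S)-5,7-bis(benzyloxy)-2-heptadecyl-6,8-diiodochroman-4-one | CCCCCCCCCCCCCCCCC[C@H]1CC(=O)c2c(OCc3ccccc3)c(I)c(OCc3ccccc3)c(I)c2O1 | intermediate
12 | methylzinc chloride | C[Zn]Cl | starting material
13 | (S)-5,7-bis(benzyloxy)-2-heptadecyl-6-iodo-8-methylchroman-4-one | CCCCCCCCCCCCCCCCC[C@H]1CC(=O)c2c(OCc3ccccc3)c(I)c(OCc3ccccc3)c(C)c2O1 | intermediate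
14 | (S)-5,7-bis(benzyloxy)-2-heptadecyl-6,8-dimethylchroman-4-one | CCCCCCCCCCCCCCCCC[C@H]1CC(=O)c2c(OCc3ccccc3)c(C)c(OCc3ccccc3)c(C)c2O1 | intermediate
15 | (S)-2-heptadecyl-5,7-dihydroxy-6,8-dimethylchroman-4-one | CCCCCCCCCCCCCCCCC[C@H]1CC(=O)c2c(O)c(C)c(O)c(C)c2O1 | target

Total step count: 7. Longest linear sequence: 7 steps (1 → 15).

Steps most likely to fail

Step 6. The second coupling at the crowded C6–I bond may stall, and iodine may be lost reductively before methyl is transferred. The fallback sets out from 6 and comes back at 14; it puts the methyl groups on before the stereocentre exists. Chromone 6 is iodinated twice with 9 and CF3CO2H to 5,7-bis(benzyloxy)-2-heptadecyl-6,8-diiodo-4H-chromen-4-one F1. This compound has no stereocentre and no retro-oxa-Michael pathway. It can therefore be forced under hot, basic Suzuki–Miyaura conditions (trimethylboroxine, Pd(dppf)Cl2, K2CO3, dioxane, 100 °C) to 5,7-bis(benzyloxy)-2-heptadecyl-6,8-dimethyl-4H-chromen-4-one F2. The copper hydride reduction of step 4 then leads through (S)-5,7-bis(benzyloxy)-4-{[diethoxy(methyl)silyl]oxy}-2-heptadecyl-6,8-dimethyl-2H-chromene F3, and after hydrolysis to 14.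

Step 4. Hydride delivery may show poor or reversed facial selectivity on this electron-rich chromone. The C4 carbonyl may also be over-reduced, or the copper enolate may open ring C by β-elimination of the phenoxide. The fallback sets out from 4 and comes back at 8; it builds C2 by a hydrogenation of well-established sense followed by a stereospecific substitution.
- Acid chloride 4 is homologated with KO2CCH2CO2Me (MgCl2, Et3N, THF) to methyl 3-oxoicosanoate F4.
- Noyori hydrogenation (H2, RuCl2[(R)-BINAP], MeOH) should give methyl (R)-3-hydroxyicosanoate F5.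
- Mitsunobu etherification with purchased 3,5-bis(benzyloxy)phenol (DIAD, PPh3, toluene) inverts the carbinol carbon to methyl (S)-3-[3,5-bis(benzyloxy)phenoxy]icosanoate F6.
- LiOH in THF/water gives (S)-3-[3,5-bis(benzyloxy)phenoxy]icosanoic acid F7.
- (CF3CO)2O in CH2Cl2 at 0 °C closes ring C by intramolecular Friedel–Crafts acylation at either of the two equivalent ortho carbons, which is 8.

Step 5. The second iodination may stall once the first iodine has twisted its neighbouring benzyloxy group out of conjugation. Forcing it may bring iodination at C3 through the enol. The fallback sets out from 8 and comes back at 11; it iodinates the free phenols instead of the ethers. Compound 8 is hydrogenolysed (H2, Pd/C, EtOAc) to (S)-2-heptadecyl-5,7-dihydroxychroman-4-one F8. Both ring A positions of this compound should react with 9 in DMF at 0 °C without acid, giving (S)-2-heptadecyl-5,7-dihydroxy-6,8-diiodochroman-4-one F9. Both phenols are then benzylated again under base-free Mitsunobu conditions (BnOH, DIAD, PPh3, THF), which spares C2 and gives 11.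

Further compounds
F1 | step 6 | 5,7-bis(benzyloxy)-2-heptadecyl-6,8-diiodo-4H-chromen-4-one | CCCCCCCCCCCCCCCCCC1=CC(=O)c2c(OCc3ccccc3)c(I)c(OCc3ccccc3)c(I)c2O1
F2 | step 6 | 5,7-bis(benzyloxy)-2-heptadecyl-6,8-dimethyl-4H-chromen-4-one | CCCCCCCCCCCCCCCCCC1=CC(=O)c2c(OCc3ccccc3)c(C)c(OCc3ccccc3)c(C)c2O1
F3 | step 6 | (S)-5,7-bis(benzyloxy)-4-{[diethoxy(methyl)silyl]oxy}-2-heptadecyl-6,8-dimethyl-2H-chromene | CCCCCCCCCCCCCCCCC[C@H]1C=C(O[Si](C)(OCC)OCC)c2c(OCc3ccccc3)c(C)c(OCc3ccccc3)c(C)c2O1
F4 | step 4 | methyl 3-oxoicosanoate | CCCCCCCCCCCCCCCCCC(=O)CC(=O)OC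
F5 | step 4 | methyl (R)-3-hydroxyicosanoate | CCCCCCCCCCCCCCCCC[C@@H](O)CC(=O)OC
F6 | step 4 | methyl (S)-3-[3,5-bis(benzyloxy)phenoxy]icosanoate | CCCCCCCCCCCCCCCCC[C@H](Oc1cc(OCc2ccccc2)cc(OCc2ccccc2)c1)CC(=O)OC
F7 | step 4 | (S)-3-[3,5-bis(benzyloxy)phenoxy]icosanoic acid | CCCCCCCCCCCCCCCCC[C@H](Oc1cc(OCc2ccccc2)cc(OCc2ccccc2)c1)CC(=O)O
F8 | step 5 | (S)-2-heptadecyl-5,7-dihydroxychroman-4-one | CCCCCCCCCCCCCCCCC[C@H]1CC(=O)c2c(O)cc(O)cc2O1
F9 | step 5 | (S)-2-heptadecyl-5,7-dihydroxy-6,8-diiodochroman-4-one | CCCCCCCCCCCCCCCCC[C@H]1CC(=O)c2c(O)c(I)c(O)c(I)c2O1
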